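**Retrosynthetic overview** (eudesmane numbering: ring A = C1–C5 and C10, ring B = C5–C10; C14 methyl on C10, C15 methyl on C4, acrylate C11(=C13)–C12 on C7, acetate on C8, propanoate on C3)
1. The plan rests on ring A: quaternary C10 (carrying C14 and the one-carbon arm C9) lies next to C5 and 1,4 to oxygenated C3, the pattern left when methacrolein (C1=C10) adds to a 2-silyloxy-3-methyl-1,3-diene (C2=C3–C4=C5).
2. End game: C3 propanoate from Luche reduction of the 4-en-3-one; C8 acetate and C12 methyl ester from opening a cis 8β,12-lactone; the lactone from iodolactonization of the C7 acrylic acid across C8=C9, then deiodination.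
3. Ring B by ring-closing metathesis (C8=C9) between the C7 vinyl and a C10 vinyl made from the cycloadduct aldehyde; the C3 silyl enol ether masks the ketone while C13 is installed, then is desaturated to the enone.
4. Ring A by enantioselective Diels–Alder reaction (bonds C1–C2 and C5–C10) of methacrolein with the (E)-diene that already carries C7.
5. Diene from a Wittig/enol silylation sequence on an aldehyde ester whose C7 centre comes from iridium-catalysed allylic alkylation of dimethyl malonate. Ring order: A, then B, then the temporary lactone.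

Key step: step 9

Assumption: 1 is a catalogue compound, and the antipode named for each chiral catalyst (steps 4 and 9) is the one predicted by the accepted facial model of its class; if a first run showed the opposite sense, the mirror-image ligand would be used with no other change.

**Step 1**
Reactants: 1 4,4-diethoxybut-1-yne
Product: 3 5,5-diethoxypent-2-yn-1-ol, via lithium acetylide 2 (not isolated)
Conditions: n-BuLi, THF, –78 °C; (CH2O)n, –78 °C → rt; aq NH4Cl
Reagents that add atoms: paraformaldehyde (as formaldehyde) C=O; n-butyllithium [Li]CCCC (its lithium stays in 2 only)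
Why: Deprotonation of the terminal alkyne and addition of the acetylide to formaldehyde (acetylide hydroxymethylation) is routine, and the acetal is inert to base.

**Step 2**
Reactants: 3 5,5-diethoxypent-2-yn-1-ol
Product: 4 (E)-5,5-diethoxypent-2-en-1-ol
Conditions: NaAlH2(OCH2CH2OMe)2 (Red-Al), THF, 0 °C → rt; aq potassium sodium tartrate
Reagents that add atoms: none
Why: Alkoxide-directed trans-hydroalumination of a propargylic alcohol should give only the (E)-allylic alcohol, the geometry that step 4 needs.

**Step 3**
Reactants: 4 (E)-5,5-diethoxypent-2-en-1-ol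
Product: 5 (E)-5,5-diethoxypent-2-en-1-yl methyl carbonate
Conditions: ClCO2Me, pyridine, CH2Cl2, 0 °C
Reagents that add atoms: methyl chloroformate COC(=O)Cl
Why: Simple O-acylation of a primary allylic alcohol under basic conditions that leave the acetal untouched.

**Step 4**
Reactants: 5 (E)-5,5-diethoxypent-2-en-1-yl methyl carbonate; 6 dimethyl malonate
Product: 7 dimethyl 2-[(3S)-5,5-diethoxypent-1-en-3-yl]propanedioate
Conditions: [Ir(cod)Cl]2 (2 mol%), (Ra,R,R)-O,O'-(1,1'-binaphthalene-2,2'-diyl) N,N-bis(1-phenylethyl)phosphoramidite (4 mol%), 1,5,7-triazabicyclo[4.4.0]dec-5-ene (TBD, 8 mol%), THF, rt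
Reagents that add atoms: none
Why: Iridium-catalysed asymmetric allylic alkylation: the cyclometallated iridium–phosphoramidite complex ionises the (E)-carbonate and the malonate attacks the substituted allyl terminus anti to the metal, so the branched product should form and the ligand antipode sets C7.

**Step 5**
Reactants: 7 dimethyl 2-[(3S)-5,5-diethoxypent-1-en-3-yl]propanedioate
Product: 8 methyl (3R)-3-(2,2-diethoxyethyl)pent-4-enoate
Conditions: LiCl, H2O, DMSO, 150 °C
Reagents that add atoms: none
Why: Krapcho dealkoxycarbonylation removes one ester; the medium is neutral to basic, so the acetal should survive, and C7 is not α to a carbonyl group, so it cannot epimerise (the descriptor changes by priority only).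

**Step 6**
Reactants: 8 methyl (3R)-3-(2,2-diethoxyethyl)pent-4-enoate
Product: 9 methyl (3R)-3-(2-oxoethyl)pent-4-enoate
Conditions: 1 M HCl, THF, 0 °C → rt
Reagents that add atoms: water O
Why: Acid-catalysed acetal hydrolysis frees the aldehyde at C5 under conditions too mild to touch the methyl ester or the non-enolisable C7 centre.

**Step 7**
Reactants: 9 methyl (3R)-3-(2-oxoethyl)pent-4-enoate; 10 3-(triphenylphosphoranylidene)butan-2-one
Product: 11 methyl (3R,5E)-3-ethenyl-6-methyl-7-oxooct-5-enoate
Conditions: toluene, 80 °C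
Reagents that add atoms: none
Why: Wittig olefination with an α-methyl ketone-stabilised ylide should give the (E)-trisubstituted enone (C4=C5) and reacts with the aldehyde only.

**Step 8**
Reactants: 11 methyl (3R,5E)-3-ethenyl-6-methyl-7-oxooct-5-enoate
Product: 12 methyl (3R,5E)-7-(tert-butyldimethylsilyloxy)-3-ethenyl-6-methylocta-5,7-dienoate
Conditions: TBSOTf, Et3N, CH2Cl2, –78 → 0 °C
Reagents that add atoms: tert-butyldimethylsilyl triflate CC(C)(C)[Si](C)(C)OS(=O)(=O)C(F)(F)F
Why: Soft enolisation (O-silylation, then loss of a proton from the α'-methyl) should give the cross-conjugated 2-silyloxydiene under kinetic control, the ketone reacting far faster than the ester and the C4=C5 geometry being retained.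

**Step 9**
Reactants: 12 methyl (3R,5E)-7-(tert-butyldimethylsilyloxy)-3-ethenyl-6-methylocta-5,7-dienoate; 13 methacrolein
Product: 14 methyl (3R)-3-{[(1R,6S)-3-(tert-butyldimethylsilyloxy)-6-formyl-2,6-dimethylcyclohex-2-en-1-yl]methyl}pent-4-enoate (endo adduct, formyl cis to the side chain on C5)
Conditions: (S)-3,3-diphenyl-1-(2-methylphenyl)tetrahydro-1H,3H-pyrrolo[1,2-c][1,3,2]oxazaborole (20 mol%) protonated with HN(SO2CF3)2 (18 mol%), CH2Cl2, –78 °C; 13 (2 equiv), then slow addition of 12
Reagents that add atoms: none
Why: The cationic boron Lewis acid binds the formyl oxygen of 13 as the s-trans enal, and the electron-rich silyloxydiene adds in a concerted, asynchronous [4+2] cycloaddition in which the nucleophilic terminus C2 bonds to the β-carbon C1 ahead of C5–C10; the closest known reaction type is the oxazaborolidinium-catalysed Diels–Alder reaction of 2-silyloxydienes with α-substituted acroleins. Ring A (C1–C5, C10) closes as a six-membered carbocycle by suprafacial addition on both partners, the (E)-geometry at C4=C5 holding the C6 chain outside the s-cis diene. C10 is set by the catalyst, whose aryl group shields the Si face of the α-carbon so that the diene bonds to the Re face whatever the configuration of remote C7; C5 follows from the endo (formyl) transition state and is a transient centre flattened in step 13, so any exo adduct converges later. The step needs the regiochemistry that places C10 next to C5 and 1,4 to C3, secured by the silyloxy group on C3 and the alkyl group on C5, which both polarise the diene toward C2. It also needs cycloaddition to outrun Mukaiyama-type addition and protodesilylation, which the low temperature, the sub-stoichiometric acid activator (no free Brønsted acid) and the TBS group are meant to secure.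

**Step 10**
Reactants: 14 Diels–Alder aldehyde
Product: 15 methyl (3R)-3-{[(1S,6R)-3-(tert-butyldimethylsilyloxy)-6-ethenyl-2,6-dimethylcyclohex-2-en-1-yl]methyl}pent-4-enoate
Conditions: Ph3PCH3Br, KN(SiMe3)2, THF, 0 °C → rt
Reagents that add atoms: methyltriphenylphosphonium bromide C[P+](c1ccccc1)(c1ccccc1)c1ccccc1.[Br-]
Why: Wittig methylenation of a non-enolisable neopentyl aldehyde is reliable and selective over the ester, and the silyl enol ether is inert to the ylide (descriptors change by priority only).

**Step 11**
Reactants: 15 divinyl silyl enol ether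
Product: 16 methyl (5S,7R,10R)-3-(tert-butyldimethylsilyloxy)-13-noreudesma-3,8-dien-12-oate (cis-fused, 5β-H; C7 arm and C10 methyl cis)
Conditions: second-generation Grubbs catalyst (H2IMes)(PCy3)Cl2Ru=CHPh (5 mol%), CH2Cl2, 40 °C
Reagents that add atoms: none
Why: Ring-closing metathesis of the two monosubstituted alkenes closes six-membered ring B at C8=C9 with loss of ethene, while the tetrasubstituted enol ether cannot take part.

**Step 12**
Reactants: 16 bicyclic ester
Product: 20 methyl (5S,7S,10R)-3-(tert-butyldimethylsilyloxy)eudesma-3,8,11(13)-trien-12-oate, via lithium ester enolate 17 (not isolated), via Mannich base 18 (not isolated), via trimethylammonium iodide 19 (not isolated)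
Conditions: LiN(i-Pr)2, THF, –78 °C; CH2=NMe2+ I–, –78 °C → rt; MeI, CH2Cl2, rt; DBU, CH2Cl2, rt
Reagents that add atoms: Eschenmoser's salt C=[N+](C)C.[I-]; lithium diisopropylamide CC(C)[N-]C(C)C.[Li+] (its lithium stays in 17 only); iodomethane CI (its methyl stays in 19 only)
Why: Ester enolate Mannich reaction with Eschenmoser's salt, then quaternisation and E1cB loss of trimethylamine (Eschenmoser methylenation), installs C13; the ketone is still masked as its silyl enol ether, so the ester is the only enolisable carbonyl group.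

**Step 13**
Reactants: 20 silyl enol ether acrylate
Product: 21 methyl (7S,10R)-3-oxoeudesma-4,8,11(13)-trien-12-oate
Conditions: Pd(OAc)2 (1.1 equiv), MeCN, rt → 40 °C
Reagents that add atoms: none
Why: Saegusa–Ito oxidation: the palladium enolate at C4 loses the C5 hydrogen by β-hydride elimination to give the tetrasubstituted 4-en-3-one, which erases the transient C5 centre so that both C5 epimers converge.

**Step 14**
Reactants: 21 enone methyl ester
Product: 22 (7S,10R)-3-oxoeudesma-4,8,11(13)-trien-12-oic acid
Conditions: LiOH·H2O, THF/H2O, 0 °C → rt; 1 M HCl to pH 3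
Reagents that add atoms: lithium hydroxide [Li+].[OH-]
Why: Saponification of the α-branched acrylate ester; the carboxylate formed is a poor Michael acceptor and the enone tolerates cold aqueous hydroxide.

**Step 15**
Reactants: 22 acrylic acid
Product: 23 (7R,8S,9S,10S)-9-iodo-3-oxoeudesma-4,11(13)-dien-12,8-olide (8β-O, 9α-I, cis-fused γ-lactone)
Conditions: I2, NaHCO3, MeCN/H2O, 0 °C, dark
Reagents that add atoms: iodine II
Why: Iodolactonization: the iodonium ion forms on the α-face of C8=C9 (anti to the axial C10 methyl) and the carboxylate held on the β-face of C7 opens it at C8 in the 5-exo mode, so the cis-fused lactone sets the 8β oxygen relative to C7; the enone and acrylate alkenes are too electron-poor to react.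

**Step 16**
Reactants: 23 iodolactone
Product: 24 (7R,8R,10R)-3-oxoeudesma-4,11(13)-dien-12,8-olide
Conditions: Bu3SnH, AIBN (cat.), benzene, 80 °C (tin hydride kept concentrated)
Reagents that add atoms: none
Why: Radical chain dehalogenation: iodine abstraction by the stannyl radical outpaces its addition to the acrylate, the hindered C9 radical is quenched by tin hydride, and the only available cyclisation onto C13 would be a disfavoured 5-endo closure.

**Step 17**
Reactants: 24 α-methylene lactone
Product: 26 methyl (7R,8R,10R)-8-hydroxy-3-oxoeudesma-4,11(13)-dien-12-oate, via potassium hydroxy carboxylate 25 (not isolated)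
Conditions: KOH (1.05 equiv), THF/H2O, 0 °C; evaporate; MeI, DMF, 0 °C → rt; crude used at once
Reagents that add atoms: potassium hydroxide [K+].[OH-]; iodomethane CI
Why: Lactone saponification (acyl–oxygen cleavage, C8 untouched) followed by SN2 O-methylation of the carboxylate gives the methyl ester without an acidic stage that would reclose the lactone.

**Step 18**
Reactants: 26 hydroxy ester
Product: 27 methyl (7R,8R,10R)-8-acetoxy-3-oxoeudesma-4,11(13)-dien-12-oate
Conditions: Ac2O, DMAP, Et3N, CH2Cl2, 0 °C
Reagents that add atoms: acetic anhydride CC(=O)OC(C)=O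
Why: DMAP-catalysed acetylation of the axial 8β-hydroxyl proceeds with retention and removes the risk of relactonization.

**Step 19**
Reactants: 27 enone acetate
Product: 28 methyl (3S,7R,8R,10R)-8-acetoxy-3-hydroxyeudesma-4,11(13)-dien-12-oate
Conditions: NaBH4, CeCl3·7H2O, MeOH, –78 °C
Reagents that add atoms: none
Why: Luche 1,2-reduction: hydride should add axially from the α-face, opposite the C10 β-methyl, to give the equatorial 3β-alcohol (3S), while the acrylate and acetate are inert at this temperature.

**Step 20**
Reactants: 28 allylic alcohol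
Product: 29 methyl (3S,7R,8R,10R)-8-acetoxy-3-propanoyloxyeudesma-4,11(13)-dien-12-oate (target CNP0198123.1)
Conditions: (EtCO)2O, DMAP, Et3N, CH2Cl2, 0 °C → rt
Reagents that add atoms: propanoic anhydride CCC(=O)OC(=O)CC
Why: DMAP-catalysed O-acylation of the secondary allylic alcohol with retention at C3 completes the target.

**Compound list**
1 | 4,4-diethoxybut-1-yne | C#CCC(OCC)OCC | starting material
2 | lithium acetylide of 1 | [Li]C#CCC(OCC)OCC | intermediate
3 | 5,5-diethoxypent-2-yn-1-ol | OCC#CCC(OCC)OCC | intermediate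
4 | (E)-5,5-diethoxypent-2-en-1-ol | OC/C=C/CC(OCC)OCC | intermediate
5 | (E)-5,5-diethoxypent-2-en-1-yl methyl carbonate | COC(=O)OC/C=C/CC(OCC)OCC | intermediate
6 | dimethyl malonate | COC(=O)CC(=O)OC | starting material
7 | dimethyl 2-[(3S)-5,5-diethoxypent-1-en-3-yl]propanedioate | C=C[C@H](CC(OCC)OCC)C(C(=O)OC)C(=O)OC | intermediate
8 | methyl (3R)-3-(2,2-diethoxyethyl)pent-4-enoate | C=C[C@@H](CC(=O)OC)CC(OCC)OCC | intermediate
9 | methyl (3R)-3-(2-oxoethyl)pent-4-enoate | C=C[C@@H](CC(=O)OC)CC=O | intermediate
10 | 3-(triphenylphosphoranylidene)butan-2-one | CC(=O)C(C)=P(c1ccccc1)(c1ccccc1)c1ccccc1 | starting material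
11 | methyl (3R,5E)-3-ethenyl-6-methyl-7-oxooct-5-enoate | C=C[C@@H](CC(=O)OC)C/C=C(C)/C(C)=O | intermediate
12 | methyl (3R,5E)-7-(tert-butyldimethylsilyloxy)-3-ethenyl-6-methylocta-5,7-dienoate | C=C[C@@H](CC(=O)OC)C/C=C(C)/C(=C)O[Si](C)(C)C(C)(C)C | intermediate
13 | methacrolein | C=C(C)C=O | starting material
14 | methyl (3R)-3-{[(1R,6S)-3-(tert-butyldimethylsilyloxy)-6-formyl-2,6-dimethylcyclohex-2-en-1-yl]methyl}pent-4-enoate | C=C[C@@H](CC(=O)OC)C[C@@H]1C(C)=C(O[Si](C)(C)C(C)(C)C)CC[C@]1(C)C=O | intermediate
15 | methyl (3R)-3-{[(1S,6R)-3-(tert-butyldimethylsilyloxy)-6-ethenyl-2,6-dimethylcyclohex-2-en-1-yl]methyl}pent-4-enoate | C=C[C@@H](CC(=O)OC)C[C@@H]1C(C)=C(O[Si](C)(C)C(C)(C)C)CC[C@]1(C)C=C | intermediate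
16 | methyl (5S,7R,10R)-3-(tert-butyldimethylsilyloxy)-13-noreudesma-3,8-dien-12-oate | COC(=O)C[C@H]1C[C@@H]2C(C)=C(O[Si](C)(C)C(C)(C)C)CC[C@]2(C)C=C1 | intermediate
17 | lithium ester enolate of 16 | COC(O[Li])=C[C@H]1C[C@@H]2C(C)=C(O[Si](C)(C)C(C)(C)C)CC[C@]2(C)C=C1 | intermediate
18 | methyl (5S,7S,10R)-13-(dimethylamino)-3-(tert-butyldimethylsilyloxy)eudesma-3,8-dien-12-oate (C11 epimers) | COC(=O)C(CN(C)C)[C@H]1C[C@@H]2C(C)=C(O[Si](C)(C)C(C)(C)C)CC[C@]2(C)C=C1 | intermediate
19 | N-methyl quaternary ammonium iodide of 18 | COC(=O)C(C[N+](C)(C)C)[C@H]1C[C@@H]2C(C)=C(O[Si](C)(C)C(C)(C)C)CC[C@]2(C)C=C1.[I-] | intermediate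
20 | methyl (5S,7S,10R)-3-(tert-butyldimethylsilyloxy)eudesma-3,8,11(13)-trien-12-oate | C=C(C(=O)OC)[C@H]1C[C@@H]2C(C)=C(O[Si](C)(C)C(C)(C)C)CC[C@]2(C)C=C1 | intermediate
21 | methyl (7S,10R)-3-oxoeudesma-4,8,11(13)-trien-12-oate | C=C(C(=O)OC)[C@H]1CC2=C(C)C(=O)CC[C@]2(C)C=C1 | intermediate
22 | (7S,10R)-3-oxoeudesma-4,8,11(13)-trien-12-oic acid | C=C(C(=O)O)[C@H]1CC2=C(C)C(=O)CC[C@]2(C)C=C1 | intermediate
23 | (7R,8S,9S,10S)-9-iodo-3-oxoeudesma-4,11(13)-dien-12,8-olide | C=C1C(=O)O[C@@H]2[C@@H](I)[C@@]3(C)CCC(=O)C(C)=C3C[C@H]12 | intermediate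
24 | (7R,8R,10R)-3-oxoeudesma-4,11(13)-dien-12,8-olide | C=C1C(=O)O[C@@H]2C[C@@]3(C)CCC(=O)C(C)=C3C[C@H]12 | intermediate
25 | potassium (7R,8R,10R)-8-hydroxy-3-oxoeudesma-4,11(13)-dien-12-oate | C=C(C(=O)[O-])[C@H]1CC2=C(C)C(=O)CC[C@]2(C)C[C@H]1O.[K+] | intermediate
26 | methyl (7R,8R,10R)-8-hydroxy-3-oxoeudesma-4,11(13)-dien-12-oate | C=C(C(=O)OC)[C@H]1CC2=C(C)C(=O)CC[C@]2(C)C[C@H]1O | intermediate
27 | methyl (7R,8R,10R)-8-acetoxy-3-oxoeudesma-4,11(13)-dien-12-oate | C=C(C(=O)OC)[C@H]1CC2=C(C)C(=O)CC[C@]2(C)C[C@H]1OC(C)=O | intermediate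
28 | methyl (3S,7R,8R,10R)-8-acetoxy-3-hydroxyeudesma-4,11(13)-dien-12-oate | C=C(C(=O)OC)[C@H]1CC2=C(C)[C@@H](O)CC[C@]2(C)C[C@H]1OC(C)=O | intermediate
29 | methyl (3S,7R,8R,10R)-8-acetoxy-3-propanoyloxyeudesma-4,11(13)-dien-12-oate | C=C(C(=O)OC)[C@H]1CC2=C(C)[C@@H](OC(=O)CC)CC[C@]2(C)C[C@H]1OC(C)=O | target

**Totals:** 20 steps; longest linear sequence 20 steps (from 1).

**Steps most likely to fail**

Step 9 (key step). The acid-labile dienol ether may be desilylated or may add to the activated aldehyde in a Mukaiyama fashion faster than it cyclises, or the catalyst may discriminate the two faces of the enal poorly. The fallback replaces catalyst control by separation. It sets out from 12 and 13 and runs the same cycloaddition with the achiral, proton-scavenging Lewis acid Me2AlCl (CH2Cl2, –78 °C). Regiochemistry and endo preference belong to the diene and remain, so 14 should form together with the ring-epimeric endo adduct, methyl (3R)-3-{[(1S,6R)-3-(tert-butyldimethylsilyloxy)-6-formyl-2,6-dimethylcyclohex-2-en-1-yl]methyl}pent-4-enoate F1. The pair is taken through steps 10 and 11 unchanged, giving from the epimer the divinyl compound methyl (3R)-3-{[(1R,6S)-3-(tert-butyldimethylsilyloxy)-6-ethenyl-2,6-dimethylcyclohex-2-en-1-yl]methyl}pent-4-enoate F2 and then the bicyclic ester methyl (5R,7R,10S)-3-(tert-butyldimethylsilyloxy)-13-noreudesma-3,8-dien-12-oate F3. On the rigid bicycle the C7 centre from step 4 acts as internal reference (C7 arm and C10 methyl cis in 16, trans in the epimer), so the two diastereomers should be separable by chromatography; the route is rejoined at 16.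

Step 17. Hydroxide may add to C13 of the α-methylene lactone in competition with acyl attack, or the γ-hydroxy ester may reclose to the lactone during methylation and handling. The fallback masks the methylene and acetylates before unveiling it. It sets out from 24: dimethylamine (THF, 0 °C) adds to C13 to give the amine adduct (7R,8R,10R)-13-(dimethylamino)-3-oxoeudesm-4-en-12,8-olide F4. KOH (THF/H2O) opens the now unreactive lactone to the potassium hydroxy carboxylate F5. Excess MeI in DMF methylates the carboxylate and quaternises the amine in one operation to the trimethylammonium hydroxy ester iodide F6. Ac2O/pyridine/DMAP gives the trimethylammonium acetoxy ester iodide F7, and DBU then expels trimethylamine to unveil the acrylate. The route is rejoined at 27 without 26 being handled.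

Step 13. Palladation of the hindered tetrasubstituted enol ether may be slow, or β-hydride loss may go toward the C15 methyl instead of C5–H and give the exocyclic enone. The fallback uses halogenation and dehydrohalogenation in place of palladium. It sets out from 20: NBS (THF, 0 °C) brominates the enol ether at C4, its regiochemistry fixed by the enol ether, to give the bromo ketone methyl (5S,7S,10R)-4-bromo-3-oxoeudesma-8,11(13)-dien-12-oate F8. Li2CO3/LiBr in DMF at 120 °C then removes HBr under equilibrating conditions to the conjugated endocyclic enone; the route is rejoined at 21.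

**Further compounds**
F1 | step 9 | methyl (3R)-3-{[(1S,6R)-3-(tert-butyldimethylsilyloxy)-6-formyl-2,6-dimethylcyclohex-2-en-1-yl]methyl}pent-4-enoate | C=C[C@@H](CC(=O)OC)C[C@H]1C(C)=C(O[Si](C)(C)C(C)(C)C)CC[C@@]1(C)C=O
F2 | step 9 | methyl (3R)-3-{[(1R,6S)-3-(tert-butyldimethylsilyloxy)-6-ethenyl-2,6-dimethylcyclohex-2-en-1-yl]methyl}pent-4-enoate | C=C[C@@H](CC(=O)OC)C[C@H]1C(C)=C(O[Si](C)(C)C(C)(C)C)CC[C@@]1(C)C=C
F3 | step 9 | methyl (5R,7R,10S)-3-(tert-butyldimethylsilyloxy)-13-noreudesma-3,8-dien-12-oate | COC(=O)C[C@H]1C[C@H]2C(C)=C(O[Si](C)(C)C(C)(C)C)CC[C@@]2(C)C=C1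
F4 | step 17 | (7R,8R,10R)-13-(dimethylamino)-3-oxoeudesm-4-en-12,8-olide (C11 epimers) | CN(C)CC1C(=O)O[C@@H]2C[C@@]3(C)CCC(=O)C(C)=C3C[C@H]12
F5 | step 17 | potassium (7R,8R,10R)-13-(dimethylamino)-8-hydroxy-3-oxoeudesm-4-en-12-oate | CN(C)CC(C(=O)[O-])[C@H]1CC2=C(C)C(=O)CC[C@]2(C)C[C@H]1O.[K+]
F6 | step 17 | methyl (7R,8R,10R)-8-hydroxy-3-oxo-13-(trimethylammonio)eudesm-4-en-12-oate iodide | C[N+](C)(C)CC(C(=O)OC)[C@H]1CC2=C(C)C(=O)CC[C@]2(C)C[C@H]1O.[I-]
F7 | step 17 | methyl (7R,8R,10R)-8-acetoxy-3-oxo-13-(trimethylammonio)eudesm-4-en-12-oate iodide | C[N+](C)(C)CC(C(=O)OC)[C@H]1CC2=C(C)C(=O)CC[C@]2(C)C[C@H]1OC(C)=O.[I-]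
F8 | step 13 | methyl (5S,7S,10R)-4-bromo-3-oxoeudesma-8,11(13)-dien-12-oate (C4 epimers) | C=C(C(=O)OC)[C@H]1C[C@@H]2C(C)(Br)C(=O)CC[C@]2(C)C=C1
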